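**Retrosynthetic overview**

- Target 8 (6,7-dimethoxy-2-(2,3,4-trimethoxyphenyl)chromen-4-one) comes from the 4-methoxyflavylium salt 7 by hydrolysis at C4 with loss of methanol.
- 7 comes from the open-chain β-methoxy enone 6 by cutting O1–C8a, the aryl ether bond of the pyranone ring. The strategy rests on this bond: it sits on the A-ring carbon para to the C6 methoxy group, where an arene radical cation accepts an oxygen nucleophile. Anodic formation of this bond closes ring C, the only ring made in the route; rings A and B are bought intact.
- 6 comes from ynone 4 and methanol 5 (oxa-Michael addition); 4 from acid chloride 2 and alkyne 3 (acyl Sonogashira); 2 from acid 1.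

Key step: step 4

Remark on the chemistry: the target has no stereocentre, so the single-enantiomer requirement is met trivially. The only stereo-element in the route is the C=C geometry of 6.

**Step 1**
Reactants: 1 2,3,4-trimethoxybenzoic acid
Product: 2 2,3,4-trimethoxybenzoyl chloride
Conditions: (COCl)2 (1.3 equiv), DMF (cat.), CH2Cl2, 0 °C to rt; concentrate, use crude
Reagents that add atoms: oxalyl chloride, O=C(Cl)C(=O)Cl
Why: Acid chloride formation via the Vilsmeier-type chloroiminium ion from DMF and oxalyl chloride should be clean, since the aryl methyl ethers are inert and the by-products are gases.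

**Step 2**
Reactants: 2 2,3,4-trimethoxybenzoyl chloride; 3 4-ethynyl-1,2-dimethoxybenzene
Product: 4 3-(3,4-dimethoxyphenyl)-1-(2,3,4-trimethoxyphenyl)prop-2-yn-1-one
Conditions: PdCl2(PPh3)2 (2 mol%), CuI (4 mol%), Et3N (1.25 equiv), THF, rt, Ar
Reagents that add atoms: none
Why: Acyl Sonogashira coupling, in which Pd(0) inserts into the C(O)–Cl bond, the copper acetylide of 3 transmetallates and reductive elimination at room temperature (no decarbonylation) should give the ynone, with the amine kept near one equivalent to avoid its conjugate addition.

**Step 3**
Reactants: 4 3-(3,4-dimethoxyphenyl)-1-(2,3,4-trimethoxyphenyl)prop-2-yn-1-one; 5 methanol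
Product: 6 (E)-3-(3,4-dimethoxyphenyl)-3-methoxy-1-(2,3,4-trimethoxyphenyl)prop-2-en-1-one (MeO trans to the ketone, dimethoxyphenyl ring cis to it)
Conditions: NaOMe (0.2 equiv), MeOH/THF 3:1, 0 °C to rt; AcOH (0.2 equiv) quench; crystallisation or Et3N-deactivated silica
Reagents that add atoms: methanol (5), CO
Why: Oxa-Michael addition, in which methoxide attacks the alkyne carbon β to the ketone and methanol protonates the allenolate and regenerates the base; reversible methoxide addition–elimination is expected to settle the double bond mainly as E, and any Z isomer can be carried on because both geometries should converge in step 4.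

**Step 4**
Reactants: 6 (E)-3-(3,4-dimethoxyphenyl)-3-methoxy-1-(2,3,4-trimethoxyphenyl)prop-2-en-1-one
Product: 7 4,6,7-trimethoxy-2-(2,3,4-trimethoxyphenyl)chromenylium tetrafluoroborate
Conditions: divided cell (glass frit), graphite felt anode, Pt cathode, constant current (ca. 2 mA cm⁻²), ca. 2.2 F mol⁻¹, rt, Ar; anolyte: 6 (0.02 M), 2,6-lutidine (1.2 equiv), Et4NBF4 (0.1 M), dry MeCN; catholyte: HBF4·OEt2 (2.5 equiv), Et4NBF4 (0.1 M), MeCN; anolyte concentrated, salt precipitated with dry Et2O and used crude
Reagents that add atoms: tetrafluoroboric acid (used as its diethyl ether complex), [H+].F[B-](F)(F)F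
Why: Proposed new method: one-electron oxidation at the anode should occur at the 3,4-dimethoxyphenyl enol ether (the aryl ketone end of the push–pull system is electron-poor), the vinylogous-ester carbonyl oxygen of the E isomer then attacks the ring carbon para to the 3-methoxy group, where spin and charge of the radical cation are concentrated, and loss of the proton to 2,6-lutidine followed by a second, very easy oxidation of the pyranyl radical gives the aromatic 4-methoxyflavylium ion. The closest known reaction types are anodic dehydrogenative C–O cyclisations in which a tethered carbonyl oxygen attacks an electron-rich arene radical cation (lactonisation of biaryl-2-carboxylic acids, benzoxazoles from anilides) and chemical oxidative cyclisations of chalcone-type enones to flavylium salts, whereas closure of a ketone oxygen onto an unfunctionalised arene C–H to give a pyrylium ring has not been shown. The pyran ring closes in a six-membered mode, best described as an oxa-6π closure of the O=C–C=C–C(aryl)=C(aryl) array in the radical cation (6-endo with respect to the arene bond C4a–C8a), and no stereocentre is created. The step needs selectivity between the two ortho carbons of ring A and against C–C coupling to ring B: the carbon para to methoxy is activated and unhindered, the other ortho carbon is flanked by a methoxy group, and ring B is deactivated by its carbonyl and could only be reached through a seven-membered closure. Z-configured material should drain through the E isomer because the C=C bond order is lowered in the radical cation, and the low concentration favours ring closure over arene–arene dimerisation. The divided cell keeps the easily reduced cation away from the cathode, lutidine stops the acid set free from protonating unreacted 6, and the cationic product is much harder to oxidise than 6, which should limit over-oxidation.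

**Step 5**
Reactants: 7 4,6,7-trimethoxy-2-(2,3,4-trimethoxyphenyl)chromenylium tetrafluoroborate
Product: 8 6,7-dimethoxy-2-(2,3,4-trimethoxyphenyl)-4H-chromen-4-one
Conditions: H2O/MeCN 1:3, 40 °C; then sat. aq NaHCO3, EtOAc extraction; crystallisation (EtOH) or chromatography
Reagents that add atoms: water, O
Why: Hydrolysis of an O-methylated vinylogous ester cation, in which water adds at C4 of the 4-methoxypyrylium ring and the hemiketal loses methanol to give the neutral 4-pyranone (the known reverse of flavone O-alkylation); adducts at C2 are reversible in the acidic medium and should drain through the C4 pathway.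

**Compound list**

1 | 2,3,4-trimethoxybenzoic acid | COc1ccc(C(=O)O)c(OC)c1OC | starting material
2 | 2,3,4-trimethoxybenzoyl chloride | COc1ccc(C(=O)Cl)c(OC)c1OC | intermediate
3 | 4-ethynyl-1,2-dimethoxybenzene | C#Cc1ccc(OC)c(OC)c1 | starting material
4 | 3-(3,4-dimethoxyphenyl)-1-(2,3,4-trimethoxyphenyl)prop-2-yn-1-one | COc1ccc(C#CC(=O)c2ccc(OC)c(OC)c2OC)cc1OC | intermediate
5 | methanol | CO | starting material
6 | (E)-3-(3,4-dimethoxyphenyl)-3-methoxy-1-(2,3,4-trimethoxyphenyl)prop-2-en-1-one | CO/C(=C/C(=O)c1ccc(OC)c(OC)c1OC)c1ccc(OC)c(OC)c1 | intermediate
7 | 4,6,7-trimethoxy-2-(2,3,4-trimethoxyphenyl)chromenylium tetrafluoroborate | COc1cc2[o+]c(-c3ccc(OC)c(OC)c3OC)cc(OC)c2cc1OC.F[B-](F)(F)F | intermediate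
8 | 6,7-dimethoxy-2-(2,3,4-trimethoxyphenyl)-4H-chromen-4-one | COc1cc2oc(-c3ccc(OC)c(OC)c3OC)cc(=O)c2cc1OC | target

**Step count**

Total steps: 5. Longest linear sequence: 5 steps (1 → 2 → 4 → 6 → 7 → 8).

**Steps most likely to fail**

1. Step 4 (proposed new method). The radical cation may dimerise through arene–arene coupling, be over-oxidised, couple to ring B through carbon, or be trapped by adventitious water before the oxygen closes the ring. The fallback uses known chemistry and buys the O1–C8a bond instead of making it. It sets out from acid chloride 2, which acylates commercial 1-(2-hydroxy-4,5-dimethoxyphenyl)ethanone F1 in pyridine (0 °C to rt) to give the aryl ester 2-acetyl-4,5-dimethoxyphenyl 2,3,4-trimethoxybenzoate F2. Baker–Venkataraman rearrangement (KOH, pyridine, 50 °C, then AcOH) should give 1-(2-hydroxy-4,5-dimethoxyphenyl)-3-(2,3,4-trimethoxyphenyl)propane-1,3-dione F3. Cyclodehydration (cat. H2SO4, AcOH, 100 °C) then comes back to the route at the target 8.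

2. Step 3. Addition may not stop after one methoxide (a second addition gives the ketal), the enol ether may hydrolyse to the 1,3-diketone on work-up or silica, or the geometry may settle unfavourably. The fallback accepts the over-addition and sets out from ynone 4. Excess NaOMe in MeOH at reflux should drive it to the ketal 3-(3,4-dimethoxyphenyl)-3,3-dimethoxy-1-(2,3,4-trimethoxyphenyl)propan-1-one F4. Acid-catalysed elimination of one methanol (pyridinium tosylate cat., toluene, 100 °C, methanol distilled off) under thermodynamic control then comes back to the route at 6.

3. Step 5. Water may add at C2 instead of C4 and open the pyran ring to a phenolic enone or diketone that closes again only slowly, or hydrolysis may stay incomplete. The fallback sets out from 7 and avoids water: anhydrous LiCl in DMF at 50 °C should remove the C4 O-methyl group by SN2 attack of chloride on the methyl carbon (dealkylation of an alkoxypyrylium salt), leaving the carbonyl oxygen in place and coming back to the route at 8.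

**Further compounds**

F1 | step 4 | 1-(2-hydroxy-4,5-dimethoxyphenyl)ethanone (purchased partner) | CC(=O)c1cc(OC)c(OC)cc1O
F2 | step 4 | 2-acetyl-4,5-dimethoxyphenyl 2,3,4-trimethoxybenzoate | CC(=O)c1cc(OC)c(OC)cc1OC(=O)c1ccc(OC)c(OC)c1OC
F3 | step 4 | 1-(2-hydroxy-4,5-dimethoxyphenyl)-3-(2,3,4-trimethoxyphenyl)propane-1,3-dione | COc1cc(O)c(C(=O)CC(=O)c2ccc(OC)c(OC)c2OC)cc1OC
F4 | step 3 | 3-(3,4-dimethoxyphenyl)-3,3-dimethoxy-1-(2,3,4-trimethoxyphenyl)propan-1-one | COc1ccc(C(OC)(OC)CC(=O)c2ccc(OC)c(OC)c2OC)cc1OC
F0 | step 5 | none | none
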